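If the isomer of the product A, isomer A for short, gathers at a steady pace g, its fraction of the charge after a time t integrates in closed form to g t, and the asked share is g t over g t plus the target's fraction.

the same everywhere: solid reagent 1.05 equiv

| charge | substrate | remark | time |
|---|---|---|---|
| Monday's | 55 mM | run made earlier |  |
| Thursday's | 86 mM | run made earlier |  |
| flask | 39 mM |  | 15 d |

| run | time / d | isomer of the product A / % | target / % |
|---|---|---|---|
| Monday's | 1.25 | 0 | 11.4 |
| Monday's | 2.08 | 1.6 | 19.1 |
| Monday's | 3.00 | 0.4 | 31.0 |
| Monday's | 5.00 | 2.0 | 31.9 |
| Monday's | 10.0 | 4.3 | 30.9 |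
| Monday's | 15.0 | 2.6 | 29.6 |
| Thursday's | 2.50 | 0.2 | 18.7 |
| Thursday's | 5.00 | 2.2 | 32.8 |
| Thursday's | 8.00 | 2.9 | 32.7 |
| Thursday's | 10.0 | 0.7 | 30.5 |
| Thursday's | 12.0 | 2.7 | 32.1 |
| Thursday's | 15.0 | 3.0 | 30.6 |

(each reading ± 1 percentage point)

- target is meant together with its idle adduct
- solid, in amounts per volume of the solution: solid reagent
- reactions considered so far: substrate + coupling partner -> intermediate + by-product; intermediate <-> target; intermediate <-> isomer of the product A; target <-> isomer of the product B; solid reagent <-> coupling partner; coupling partner + target <-> idle adduct
- at the start none of the solid reagent is in solution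

- share of isomer of the product A in isomer of the product A plus target at 12 h
- share of isomer of the product A in isomer of the product A plus target at 2.5 d
- share of isomer of the product A in isomer of the product A plus target at 15 d

You can get g twice, from two runs that share no reading. A line through the origin gives 0.00265 d⁻¹ for Monday's run and 0.00211 d⁻¹ for Thursday's. Carried to 15 d, the two part by 0.8 percentage points, against a scatter of 1 point on one reading, so you can trust them together. Their mean, 0.00238 d⁻¹, is the creep rate as these readings show it, the fraction of the charge that isomer A gains per day.

By the readings, the target climbs on average at 5.68 mM d⁻¹ up to 3.00 d in Monday's run and at 5.64 mM d⁻¹ up to 5.00 d in Thursday's. With 39 mM charged, the same pace means a gain of 0.145 d⁻¹ of the charge in the new flask. While both species climb in step, the share is g over g plus that gain, which gives 1.61% at 12 h. On this reckoning the climb in the new flask reaches the late target fraction, 30.1% by the readings at 15.0 d, after 2.08 d, which is earlier than 2.5 d. With the target flat from then on, your reckoning gives 1.94% at 2.5 d and 10.6% at 15 d.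

The forecast says 3%, 5% and 7.5%, the last “since the plateau looks concentration-independent”. Your reckoning stands lower than the forecast at the two early times and higher at the end.

The flask gives 1.55%, 2.58% and 9.94%, all within the forecast's tolerance.

    substrate + coupling partner → intermediate + by-product (k = 4.20 L mol⁻¹ h⁻¹)
    intermediate ⇌ target (K = 2.90, k = 0.0620 h⁻¹)
    intermediate ⇌ isomer of the product A (K = 2.50, k = 8.20 × 10⁻⁴ h⁻¹)
    target ⇌ isomer of the product B (K = 2.00, k = 0.0500 h⁻¹)
    solid reagent ⇌ coupling partner, rate k5*(cs5 - [coupling partner]) while solid is left; crystals form when [coupling partner] > cs5 (solubility = 22.0 mM, k = 0.0410 h⁻¹)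
    coupling partner + target ⇌ idle adduct, settled at all times (K = 72.0 L mol⁻¹)

At 15.0 d, g t gives isomer A 3.57% of the charge, and the new flask holds 3.36%. The neighbour charged with 0.630 equiv of solid reagent ends with solid reagent, its limiting reagent, at 0% of its own charge and substrate at 37.0% of the substrate charged. Scaling g and the target by the ratio of reagent charges, 0.600, gives that neighbour isomer A 2.14% and target 18.1%, with the share unchanged at 10.6%. That neighbour holds 2.31% and 18.1%, and its share at 15 d is 11.3%.

The data come from a simulation for substances that don't exist; the scatter is artificial.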